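**Plan**

Ring numbering follows the target: C1 = carbonyl carbon, C2=C3 = alkene, C4 = allylic CH2, C5 = carbinol carbon, C6 = CH2 between C5 and C1.
Retrosynthesis: first C2=C3 goes back to a saturated ketone with silicon on C2; then C1–C2 and C3–C4 are cut together while C1–C4 is joined, giving a cyclobutanone (C1, C6, C5, C4) with an O–SiMe2–CH=CH2 tether on the C5 oxygen; last, C5–chain is cut to nonadecylmagnesium bromide and 3-(benzyloxy)cyclobutan-1-one.
Enabling feature: joining C1 to C4 across C6–C5 gives a strained four-membered ketone with a mirror plane through C1, C5, the oxygen and the chain; the C5 oxygen is two atoms (O, Si) from C2, so a vinylsilyl ether can deliver C2–C3 into the temporary C1–C4 bond.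
Forward order: the chain is joined to the four-membered ring, the ketone is unveiled, the tether is attached, and the six-membered carbocycle then arises inside a 2-oxa-3-silabicyclo[2.2.2]octanone; Si–C2 and Si–O are cleaved afterwards and C2=C3 is introduced through the enolate that the silicon marks.
Stereochemistry: C5, the only stereocentre, is created in the key step by ligand-controlled choice between the two enantiotopic C(O)–CH2 bonds of the cyclobutanone; nothing later touches it.

Key step: step 5

Assumption: the sense of induction of the phosphoramidite cannot be predicted with confidence; the ligand antipode that leads to (1S,4R)-9 is the one meant.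

**Route**

Step 1
Reactants: 1 1-bromononadecane; 2 3-(benzyloxy)cyclobutan-1-one
Product: 4 3-(benzyloxy)-1-nonadecylcyclobutan-1-ol, via nonadecylmagnesium bromide 3 (not isolated)
Conditions: Mg, THF, 45 °C; then 2, LaCl3·2LiCl (0.3 equiv), THF, −20 → 0 °C; 1 M aq. HCl, 0 °C
Reagents that add atoms: none
Why: Grignard formation and 1,2-addition to the ketone, with the lanthanum salt favouring addition over enolisation and loss of benzyloxide; the product should be a cis/trans mixture of two achiral isomers that converge at 6.

Step 2
Reactants: 4 3-(benzyloxy)-1-nonadecylcyclobutan-1-ol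
Product: 5 1-nonadecylcyclobutane-1,3-diol
Conditions: H2 (1 atm), 10% Pd/C, THF/EtOH, rt
Reagents that add atoms: none
Why: Hydrogenolysis of the benzyl ether over palladium should leave the tertiary cyclobutanol and the saturated chain untouched.

Step 3
Reactants: 5 1-nonadecylcyclobutane-1,3-diol
Product: 6 3-hydroxy-3-nonadecylcyclobutan-1-one
Conditions: Dess–Martin periodinane (1.2 equiv), CH2Cl2, 0 °C → rt, short reaction time
Reagents that add atoms: none
Why: Dess–Martin oxidation takes only the secondary alcohol to the ketone under non-basic conditions (the tertiary alcohol cannot be oxidised), which also removes the cis/trans isomerism.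

Step 4
Reactants: 6 3-hydroxy-3-nonadecylcyclobutan-1-one; 7 chloro(ethenyl)dimethylsilane
Product: 8 3-{[ethenyl(dimethyl)silyl]oxy}-3-nonadecylcyclobutan-1-one
Conditions: imidazole (2.0 equiv), DMAP (5 mol %), CH2Cl2, 0 °C
Reagents that add atoms: 7 chloro(ethenyl)dimethylsilane, C=C[Si](C)(C)Cl
Why: Silylation of the tertiary alcohol with a small chlorosilane under imidazole/DMAP catalysis should install the temporary O–Si–vinyl tether under conditions too weakly basic for retro-aldol opening of the four-membered ring.

Step 5
Reactants: 8 3-{[ethenyl(dimethyl)silyl]oxy}-3-nonadecylcyclobutan-1-one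
Product: 9 (1S,4R)-3,3-dimethyl-1-nonadecyl-2-oxa-3-silabicyclo[2.2.2]octan-5-one
Conditions: Ni(cod)2 (10 mol %), BINOL-derived N,N-bis(1-phenylethyl)phosphoramidite (20 mol %; diastereomer with the axis unlike both benzylic centres, antipode chosen for (1S,4R)-9), toluene, 60 °C; filtration through Florisil under argon, used directly
Reagents that add atoms: none
Why: Proposed new method: zerovalent nickel, bound to the vinylsilane and the strained C=O, should undergo oxidative cyclisation that joins the internal vinyl carbon (C2) to the carbonyl carbon (C1), after which β-carbon elimination opens the four-membered ring at C1–C4 (strain release, C=O restored) and C(sp3)–C(sp3) reductive elimination from divalent nickel joins the terminal vinyl carbon (C3) to C4. The closest known reaction type is the nickel-catalysed intramolecular insertion of a styrene-type alkene, tethered to C3 of a cyclobutanone through an ortho-phenylene unit, into the acyl–carbon bond to give benzobicyclo[2.2.2]octenones, including an enantioselective phosphoramidite version; new here are the O–Si tether and a vinylsilane as the alkene. The oxasilinane ring closes in a 6-exo sense at the internal alkene carbon (the 7-endo alternative is disfavoured by the two-atom tether), and the carbocycle closes by reductive elimination from a seven-membered nickelacycle, a formal two-carbon ring expansion of the cyclobutanone. C5 becomes stereogenic through the choice between the enantiotopic C(O)–CH2 bonds, which follows from the alkene face bound in the ligand-controlled oxidative cyclisation (catalyst control), and C2 is fixed relative to C5 by the bicyclo[2.2.2] frame. The step needs reductive elimination to outrun β-hydride elimination at C2–H and needs the silicon to stay on carbon; the compact tether should secure the first, and the bridgehead position of C2 should secure the second, because a 1,3-silyl shift to oxygen would give a bridgehead enol ether against Bredt's rule.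

Step 6
Reactants: 9 (1S,4R)-3,3-dimethyl-1-nonadecyl-2-oxa-3-silabicyclo[2.2.2]octan-5-one
Product: 12 (5S)-5-hydroxy-5-nonadecyl-2-(phenylselanyl)cyclohexan-1-one, via ammonium enolate 10 (not isolated), via fluorosilyl ether selenide 11 (not isolated)
Conditions: Bu4N[Ph3SiF2] (1.1 equiv), THF, −40 °C; PhSeCl (1.2 equiv), −78 °C; then AcOH (2 equiv), Bu4NF (1.2 equiv), 0 °C
Reagents that add atoms: benzeneselenenyl chloride, Cl[Se]c1ccccc1
Why: Fluoride-induced C–Si cleavage of the α-silyl ketone should release the enolate regiospecifically at C1–C2 (the silicon marks the carbon), which is selenenylated at C2 before it can equilibrate, and buffered fluoride then removes the fluorosilyl group from the C5 oxygen; the configuration at C2 is immaterial.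

Step 7
Reactants: 12 (5S)-5-hydroxy-5-nonadecyl-2-(phenylselanyl)cyclohexan-1-one
Product: 14 (S)-5-hydroxy-5-nonadecylcyclohex-2-en-1-one, via selenoxide 13 (not isolated)
Conditions: H2O2 (30% aq., 3 equiv; the excess oxidises the benzeneselenenic acid on to the seleninic acid), pyridine (2 equiv), CH2Cl2, 0 °C → rt
Reagents that add atoms: none
Why: Oxidation to the selenoxide and syn-elimination at or below room temperature can only engage a hydrogen on C3, so the C2=C3 enone should form without acid or base strong enough to dehydrate the β-hydroxy ketone, and C5 is untouched.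

**Compound list**

1 | 1-bromononadecane | CCCCCCCCCCCCCCCCCCCBr | starting material
2 | 3-(benzyloxy)cyclobutan-1-one | O=C1CC(OCc2ccccc2)C1 | starting material
3 | nonadecylmagnesium bromide | CCCCCCCCCCCCCCCCCCC[Mg]Br | intermediate
4 | 3-(benzyloxy)-1-nonadecylcyclobutan-1-ol (cis/trans mixture, both achiral) | OC1(CCCCCCCCCCCCCCCCCCC)CC(OCc2ccccc2)C1 | intermediate
5 | 1-nonadecylcyclobutane-1,3-diol (cis/trans mixture, both achiral) | OC1(CCCCCCCCCCCCCCCCCCC)CC(O)C1 | intermediate
6 | 3-hydroxy-3-nonadecylcyclobutan-1-one | O=C1CC(O)(CCCCCCCCCCCCCCCCCCC)C1 | intermediate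
7 | chloro(ethenyl)dimethylsilane | C=C[Si](C)(C)Cl | starting material
8 | 3-{[ethenyl(dimethyl)silyl]oxy}-3-nonadecylcyclobutan-1-one | O=C1CC(CCCCCCCCCCCCCCCCCCC)(O[Si](C)(C)C=C)C1 | intermediate
9 | (1S,4R)-3,3-dimethyl-1-nonadecyl-2-oxa-3-silabicyclo[2.2.2]octan-5-one | CCCCCCCCCCCCCCCCCCC[C@]12CC[C@H](C(=O)C1)[Si](C)(C)O2 | intermediate
10 | tetrabutylammonium (5S)-5-{[fluoro(dimethyl)silyl]oxy}-5-nonadecylcyclohex-1-en-1-olate | CCCCCCCCCCCCCCCCCCC[C@]1(O[Si](C)(C)F)CCC=C([O-])C1.CCCC[N+](CCCC)(CCCC)CCCC | intermediate
11 | (5S)-5-{[fluoro(dimethyl)silyl]oxy}-5-nonadecyl-2-(phenylselanyl)cyclohexan-1-one (C2 epimers) | CCCCCCCCCCCCCCCCCCC[C@]1(O[Si](C)(C)F)CCC([Se]c2ccccc2)C(=O)C1 | intermediate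
12 | (5S)-5-hydroxy-5-nonadecyl-2-(phenylselanyl)cyclohexan-1-one (C2 epimers) | CCCCCCCCCCCCCCCCCCC[C@]1(O)CCC([Se]c2ccccc2)C(=O)C1 | intermediate
13 | (5S)-5-hydroxy-5-nonadecyl-2-(phenylseleninyl)cyclohexan-1-one | CCCCCCCCCCCCCCCCCCC[C@]1(O)CCC([Se](=O)c2ccccc2)C(=O)C1 | intermediate
14 | (S)-5-hydroxy-5-nonadecylcyclohex-2-en-1-one | CCCCCCCCCCCCCCCCCCC[C@]1(O)CC=CC(=O)C1 | target

**Step count and risks**

Total steps: 7. Longest linear sequence: 7 steps (1 → 14).

Steps most likely to fail:

1. Step 5. The vinylsilane may fail to engage the carbonyl in oxidative cyclisation, β-hydride elimination at C2–H may outrun C3–C4 reductive elimination and open the ring, or the ligand may discriminate the enantiotopic C(O)–CH2 bonds poorly. The fallback uses known chemistry only and gives up the ring expansion; it sets out from Grignard reagent 3 and comes back at 14.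
 - Addition of 3 to 3-ethoxycyclohex-2-en-1-one and work-up with 1 M aq. HCl (Stork–Danheiser transposition) should give 3-nonadecylcyclohex-2-en-1-one F1.
 - Amine-salt-catalysed asymmetric nucleophilic epoxidation (9-amino-9-deoxy-epi-cinchona alkaloid trifluoroacetate, aq. H2O2, dioxane, 50 °C; the pseudoenantiomer that gives the (1S,6S) series) should give (1S,6S)-6-nonadecyl-7-oxabicyclo[4.1.0]heptan-2-one F2.
 - Kinetic enolisation on the only open side (LDA, THF, −78 °C) and dehydrogenation with N-tert-butylbenzenesulfinimidoyl chloride should give (1S,6S)-6-nonadecyl-7-oxabicyclo[4.1.0]hept-3-en-2-one F3.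
 - Reductive cleavage of the Cα–O bond with SmI2 (2.2 equiv, THF/MeOH, −90 °C) should give 14.

2. Step 6. Proton transfer may move the enolate to C1–C6, from where the C5 oxygen is expelled (loss of the stereocentre, then aromatisation), or adventitious water may simply protonate C2. The fallback sets out from 9 and comes back at 14. Deliberate protodesilylation and Si–O cleavage with aqueous HF in MeCN at 0 °C should give (S)-3-hydroxy-3-nonadecylcyclohexan-1-one F4. Direct dehydrogenation with 2-iodoxybenzoic acid (DMSO, 65 °C) should then give 14; the fully substituted C5 leaves C2–C3 as the only position that can be desaturated.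

3. Step 4. Base-induced retro-aldol opening of the strained β-hydroxy ketone 6 may compete during silylation, and 6 may already dehydrate in step 3. The fallback sets out from 4 and comes back at 8, so the free hydroxy ketone never exists.
 - Silylation of 4 with 7 (imidazole, CH2Cl2) should give {[3-(benzyloxy)-1-nonadecylcyclobutyl]oxy}(ethenyl)dimethylsilane F5.
 - Oxidative debenzylation with DDQ (CH2Cl2/H2O, visible light), which spares the vinylsilane that hydrogenolysis would reduce, should give 3-{[ethenyl(dimethyl)silyl]oxy}-3-nonadecylcyclobutan-1-ol F6.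
 - Dess–Martin oxidation should give 8.

**Further compounds**

F1 | step 5 | 3-nonadecylcyclohex-2-en-1-one | O=C1C=C(CCCCCCCCCCCCCCCCCCC)CCC1
F2 | step 5 | (1S,6S)-6-nonadecyl-7-oxabicyclo[4.1.0]heptan-2-one | CCCCCCCCCCCCCCCCCCC[C@]12CCCC(=O)[C@H]1O2
F3 | step 5 | (1S,6S)-6-nonadecyl-7-oxabicyclo[4.1.0]hept-3-en-2-one | CCCCCCCCCCCCCCCCCCC[C@]12CC=CC(=O)[C@H]1O2
F4 | step 6 | (S)-3-hydroxy-3-nonadecylcyclohexan-1-one | CCCCCCCCCCCCCCCCCCC[C@]1(O)CCCC(=O)C1
F5 | step 4 | {[3-(benzyloxy)-1-nonadecylcyclobutyl]oxy}(ethenyl)dimethylsilane | C=C[Si](C)(C)OC1(CCCCCCCCCCCCCCCCCCC)CC(OCc2ccccc2)C1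
F6 | step 4 | 3-{[ethenyl(dimethyl)silyl]oxy}-3-nonadecylcyclobutan-1-ol | C=C[Si](C)(C)OC1(CCCCCCCCCCCCCCCCCCC)CC(O)C1
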